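The plan disconnects the diaryl ether bond between the oxygen on C3 of ring A (the arene whose C4 oxygen carries the sulfate) and C4 of ring B (the 1,4-phenylene). An intramolecular copper-catalysed Ullmann coupling forms this O–C bond and closes the 24-membered ring in one operation. Because the C4 oxygen of ring A is masked as an allyl ether, the C3 hydroxyl is the only phenol available. The precursor is a linear spermidine diamide: N1 carries (E)-4-iodocinnamoyl, N8 carries (E)-4-allyloxy-3-hydroxycinnamoyl and N4 a 2-(trimethylsilyl)ethyl carbamate (Teoc). N1 and N8 are told apart by starting from N1,N4-bis-Boc-spermidine.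

Key step: step 8

Remark on locants: in ring A, C1 bears the propenoyl chain, C3 the ether oxygen and C4 the sulfate oxygen; in ring B, C1 bears its propenoyl chain and C4 the ether oxygen; in spermidine, N1 sits on the three-carbon arm, N4 is central and N8 sits on the four-carbon arm.

Remark on regiochemistry: the two primary amines of a spermidine protected only at N4 are nearly equivalent. The route therefore uses commercially available N1,N4-bis-Boc-spermidine, in which N8 is the only free amine, and places the Teoc group on N4 after both amides are in place. The Teoc group is not put on earlier because it would not survive acidic Boc removal.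

Assumption: the target is isolated as its inner salt (N4 ammonium, aryl sulfate), which has the same composition as the drawn neutral form.

Step 1
Reactants: 1 3,4-dihydroxybenzaldehyde
Product: 2 3-hydroxy-4-(prop-2-en-1-yloxy)benzaldehyde
Conditions: allyl bromide (1.1 equiv), NaHCO3 (1.5 equiv), NaI (0.2 equiv), DMF, 40 °C
Reagents that add atoms: allyl bromide, C=CCBr
Why: Williamson ether synthesis in which NaHCO3 ionises only the more acidic C4 hydroxyl (its phenoxide is conjugated with the para formyl group), so mono-allylation at O4 is expected while the C3 hydroxyl stays free.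

Step 2
Reactants: 2 3-hydroxy-4-(prop-2-en-1-yloxy)benzaldehyde
Product: 3 (E)-3-[3-hydroxy-4-(prop-2-en-1-yloxy)phenyl]prop-2-enoic acid
Conditions: malonic acid (2 equiv), pyridine, piperidine (cat.), 85 °C; aq. HCl work-up
Reagents that add atoms: malonic acid, OC(=O)CC(=O)O
Why: Knoevenagel–Doebner condensation with in situ decarboxylation should give the thermodynamically favoured E acid, and the allyl aryl ether is far below the temperature of a Claisen rearrangement.

Step 3
Reactants: 4 4-iodobenzaldehyde
Product: 5 (E)-3-(4-iodophenyl)prop-2-enoic acid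
Conditions: malonic acid (2 equiv), pyridine, piperidine (cat.), 90 °C; aq. HCl work-up
Reagents that add atoms: malonic acid, OC(=O)CC(=O)O
Why: Knoevenagel–Doebner condensation with in situ decarboxylation should give the E acid, and the aryl iodide is inert to these conditions.

Step 4
Reactants: 5 (E)-3-(4-iodophenyl)prop-2-enoic acid
Product: 6 2,5-dioxopyrrolidin-1-yl (E)-3-(4-iodophenyl)prop-2-enoate
Conditions: N-hydroxysuccinimide (1.1 equiv), EDC·HCl (1.2 equiv), CH2Cl2/THF, 0 °C to rt
Reagents that add atoms: N-hydroxysuccinimide, ON1C(=O)CCC1=O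
Why: carbodiimide-mediated esterification with N-hydroxysuccinimide should give a crystalline, storable active ester that can be dosed exactly in step 7.

Step 5
Reactants: 3 (E)-3-[3-hydroxy-4-(prop-2-en-1-yloxy)phenyl]prop-2-enoic acid; 7 N1,N4-bis-Boc-spermidine [tert-butyl N-(4-aminobutyl)-N-[3-(tert-butoxycarbonylamino)propyl]carbamate]
Product: 8 N8-[(E)-4-allyloxy-3-hydroxycinnamoyl]-N1,N4-bis-Boc-spermidine
Conditions: EDC·HCl (1.2 equiv), HOBt (1.2 equiv), DMF, 0 °C to rt
Reagents that add atoms: none
Why: carbodiimide/HOBt amide coupling at the only free amine (N8) of 7 should proceed cleanly, because the unprotected phenol of 3 is a far poorer acyl acceptor than a primary amine.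

Step 6
Reactants: 8 N8-[(E)-4-allyloxy-3-hydroxycinnamoyl]-N1,N4-bis-Boc-spermidine
Product: 9 N8-[(E)-4-allyloxy-3-hydroxycinnamoyl]spermidine dihydrochloride
Conditions: HCl (4 M in 1,4-dioxane), 0 °C to rt; filtration of the salt
Reagents that add atoms: hydrogen chloride, Cl
Why: acidolysis of both tert-butyl carbamates with anhydrous HCl should leave the allyl aryl ether, the phenol and the cinnamamide untouched and deliver the diamine as its dihydrochloride.

Step 7
Reactants: 9 N8-[(E)-4-allyloxy-3-hydroxycinnamoyl]spermidine dihydrochloride; 6 2,5-dioxopyrrolidin-1-yl (E)-3-(4-iodophenyl)prop-2-enoate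
Product: 11 N1-[(E)-4-iodocinnamoyl]-N8-[(E)-4-allyloxy-3-hydroxycinnamoyl]-N4-[2-(trimethylsilyl)ethoxycarbonyl]spermidine, via N4-unprotected diamide 10 (not isolated)
Conditions: Et3N (2.2 equiv), DMF, −20 °C, 6 (0.95 equiv) added over 2 h, −20 to 0 °C; then Teoc-OSu (1.1 equiv), Et3N (1.2 equiv), rt
Reagents that add atoms: N-[2-(trimethylsilyl)ethoxycarbonyloxy]succinimide (Teoc-OSu), C[Si](C)(C)CCOC(=O)ON1C(=O)CCC1=O
Why: primary-selective aminolysis of an N-hydroxysuccinimide ester at low temperature (the unhindered N1 amine reacts much faster than the dialkyl N4 amine, as known for polyamines) is followed in the same flask by carbamate formation at the remaining N4–H with Teoc-OSu, the phenol being less nucleophilic than either amine.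

Step 8
Reactants: 11 N1-[(E)-4-iodocinnamoyl]-N8-[(E)-4-allyloxy-3-hydroxycinnamoyl]-N4-[2-(trimethylsilyl)ethoxycarbonyl]spermidine
Product: 12 O-allyl N4-Teoc macrocycle (24-membered ring; ether oxygen from ring A C3 to ring B C4; both alkenes E)
Conditions: CuI (0.5 equiv), N,N-dimethylglycine hydrochloride (1.5 equiv), Cs2CO3 (5 equiv), degassed 1,4-dioxane, 90 °C, 11 added by syringe pump over 12 h (final 2 mM), dark
Reagents that add atoms: none
Why: Cs2CO3 ionises the only free phenol (ring A C3–OH), the phenoxide binds monovalent copper carrying the N,N-dimethylglycinate ligand, oxidative addition into the ring B C4–I bond gives an aryl trivalent copper phenoxide, and C–O reductive elimination forms the O–C4(ring B) bond and returns monovalent copper. The closest known reaction type is the ligand-accelerated intramolecular Ullmann diaryl ether synthesis, which is established for macrocyclic diaryl ethers. The single new ring, the 24-membered macrocycle, is closed end to end by intramolecular O-arylation of the seco-diamide; the rigid E-propenamide units on both rings preorganise the chain, and the electron-withdrawing acrylamide para to iodine eases oxidative addition. No stereocentre is formed and the E-alkenes should not be touched at 90 °C in the dark. The step needs O- over N-arylation and ring closure over oligomerisation: the carbonate base deprotonates the phenol but not the amides, N4 is blocked as its carbamate, the C4 oxygen of ring A is blocked as the allyl ether, and slow addition keeps the stationary concentration of 11 low.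

Step 9
Reactants: 12 O-allyl N4-Teoc macrocycle
Product: 13 N4-Teoc macrocycle with free ring A C4 hydroxyl
Conditions: Pd(PPh3)4 (5 mol %), morpholine (10 equiv), THF, rt
Reagents that add atoms: none
Why: Tsuji–Trost type deallylation, in which zerovalent palladium ionises the allyl aryl ether to a π-allyl complex that morpholine captures, should leave the carbamate, the amides, the diaryl ether and the E-alkenes untouched.

Step 10
Reactants: 13 N4-Teoc macrocycle with free ring A C4 hydroxyl
Product: 15 sodium salt of the N4-Teoc macrocycle ring A C4 sulfate, via pyridinium aryl sulfate 14 (not isolated)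
Conditions: SO3·pyridine (5 equiv), pyridine, 40 °C; then aq. NaHCO3, C18 chromatography
Reagents that add atoms: sulfur trioxide–pyridine complex, O=S(=O)([O-])[n+]1ccccc1; NaHCO3, [Na+].OC([O-])=O
Why: O-sulfation of the phenol with the SO3–pyridine complex followed by cation exchange should give the base-stable sulfate monoester salt, since amide N–H groups and the carbamate do not react with this reagent.

Step 11
Reactants: 15 sodium salt of the N4-Teoc macrocycle ring A C4 sulfate
Product: 16 CID124202369 (macrocycle with ring A C4 hydrogen sulfate and free N4–H, isolated as the inner salt)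
Conditions: Bu4NF (3 equiv), THF, 45 °C; AcOH to pH 6, C18 chromatography (water/MeCN)
Reagents that add atoms: none
Why: fluoride-induced β-elimination of the 2-(trimethylsilyl)ethyl carbamate releases ethene and CO2 under non-acidic conditions that an aryl sulfate monoester tolerates, and buffering to pH 6 should give the inner salt.

Compound list
1 | 3,4-dihydroxybenzaldehyde | O=Cc1ccc(O)c(O)c1 | starting material
2 | 3-hydroxy-4-(prop-2-en-1-yloxy)benzaldehyde | O=Cc1ccc(OCC=C)c(O)c1 | intermediate
3 | (E)-3-[3-hydroxy-4-(prop-2-en-1-yloxy)phenyl]prop-2-enoic acid (ring A acid) | OC(=O)/C=C/c1ccc(OCC=C)c(O)c1 | intermediate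
4 | 4-iodobenzaldehyde | O=Cc1ccc(I)cc1 | starting material
5 | (E)-3-(4-iodophenyl)prop-2-enoic acid (ring B acid) | OC(=O)/C=C/c1ccc(I)cc1 | intermediate
6 | 2,5-dioxopyrrolidin-1-yl (E)-3-(4-iodophenyl)prop-2-enoate | O=C(/C=C/c1ccc(I)cc1)ON1C(=O)CCC1=O | intermediate
7 | N1,N4-bis-Boc-spermidine, tert-butyl N-(4-aminobutyl)-N-[3-(tert-butoxycarbonylamino)propyl]carbamate | NCCCCN(C(=O)OC(C)(C)C)CCCNC(=O)OC(C)(C)C | starting material
8 | N8-[(E)-4-allyloxy-3-hydroxycinnamoyl]-N1,N4-bis-Boc-spermidine | CC(C)(C)OC(=O)NCCCN(C(=O)OC(C)(C)C)CCCCNC(=O)/C=C/c1ccc(OCC=C)c(O)c1 | intermediate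
9 | N8-[(E)-4-allyloxy-3-hydroxycinnamoyl]spermidine dihydrochloride | Cl.Cl.NCCCNCCCCNC(=O)/C=C/c1ccc(OCC=C)c(O)c1 | intermediate
10 | N1-[(E)-4-iodocinnamoyl]-N8-[(E)-4-allyloxy-3-hydroxycinnamoyl]spermidine (N4–H free) | O=C(/C=C/c1ccc(I)cc1)NCCCNCCCCNC(=O)/C=C/c1ccc(OCC=C)c(O)c1 | intermediate
11 | N1-[(E)-4-iodocinnamoyl]-N8-[(E)-4-allyloxy-3-hydroxycinnamoyl]-N4-[2-(trimethylsilyl)ethoxycarbonyl]spermidine (seco precursor) | Ic1ccc(cc1)/C=C/C(=O)NCCCN(C(=O)OCC[Si](C)(C)C)CCCCNC(=O)/C=C/c1ccc(OCC=C)c(O)c1 | intermediate
12 | O-allyl N4-Teoc macrocycle (24-membered, diaryl ether ring A C3–O–ring B C4, both alkenes E) | O=C1/C=C/c2ccc(OCC=C)c(c2)Oc2ccc(cc2)/C=C/C(=O)NCCCN(C(=O)OCC[Si](C)(C)C)CCCCN1 | intermediate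
13 | N4-Teoc macrocycle with free ring A C4 hydroxyl | O=C1/C=C/c2ccc(O)c(c2)Oc2ccc(cc2)/C=C/C(=O)NCCCN(C(=O)OCC[Si](C)(C)C)CCCCN1 | intermediate
14 | pyridinium salt of the N4-Teoc macrocycle ring A C4 sulfate | O=C1/C=C/c2ccc(OS(=O)(=O)[O-])c(c2)Oc2ccc(cc2)/C=C/C(=O)NCCCN(C(=O)OCC[Si](C)(C)C)CCCCN1.c1cc[nH+]cc1 | intermediate
15 | sodium salt of the N4-Teoc macrocycle ring A C4 sulfate | O=C1/C=C/c2ccc(OS(=O)(=O)[O-])c(c2)Oc2ccc(cc2)/C=C/C(=O)NCCCN(C(=O)OCC[Si](C)(C)C)CCCCN1.[Na+] | intermediate
16 | CID124202369, macrocycle with ring A C4 hydrogen sulfate and free N4–H (both alkenes E) | O=C1/C=C/c2ccc(OS(=O)(=O)O)c(c2)Oc2ccc(cc2)/C=C/C(=O)NCCCNCCCCN1 | target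

Total step count: 11. Longest linear sequence: 9 steps (steps 1, 2, 5, 6, 7, 8, 9, 10, 11, from 1 to 16).

Steps most likely to fail

Step 8. Intermolecular O-arylation may outrun ring closure and give oligomers, the amide nitrogens may be arylated, or iodine may be lost reductively from ring B. The fallback closes the same O–C bond by an oxidative Chan–Evans–Lam coupling of a boronic acid instead of an Ullmann coupling of an iodide. It sets out from 9. Commercial (E)-3-(4-boronophenyl)prop-2-enoic acid (OC(=O)/C=C/c1ccc(cc1)B(O)O) would be converted with N-hydroxysuccinimide and EDC·HCl into the succinimidyl ester of (E)-4-boronocinnamic acid F1. F1 would acylate N1 of 9 (Et3N, DMF, −20 °C) to the N4-unprotected boronic acid diamide F2, which would be treated in the same flask with Teoc-OSu to give the N4-Teoc arylboronic acid seco-diamide F3. F3 would then be cyclised with Cu(OAc)2 (2 equiv), pyridine, Et3N and 4 Å molecular sieves in CH2Cl2 under air at room temperature and high dilution. In that coupling the divalent copper phenoxide is transmetallated by the boronic acid and C–O reductive elimination follows oxidation to trivalent copper. The fallback comes back to the route at 12.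

Step 7. Discrimination between the primary N1 and the secondary N4 amine may be incomplete, giving N4-acyl and bis-acyl material, and the phenol may be acylated to a small extent. The fallback ties N1 and N4 together temporarily so that only one amine N–H remains. It sets out from 9. After liberation of the free base, aqueous formaldehyde (1.0 equiv, EtOH/water, rt) would bridge the 1,3-diamine unit to give the 1-substituted hexahydropyrimidine F4. Its single amine N–H (N1) would be acylated with 6 (Et3N, CH2Cl2, rt) to the N-acyl hexahydropyrimidine F5. The aminal would be opened with malonic acid and pyridine in refluxing EtOH, where the released formaldehyde is scavenged by Knoevenagel condensation. This gives 10, where the fallback comes back to the route; 10 is converted to 11 with Teoc-OSu as in the second half of step 7.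

Step 11. Fluoride-induced fragmentation of the hindered carbamate may be slow or incomplete, part of the sulfate may be lost during long treatment or acidification, and the inner salt may be hard to separate from tetrabutylammonium salts. The fallback carries the sulfate as a neutral, acid-stable diester so that the carbamate can be removed with acid. It sets out from 13. Treatment with 2,2,2-trichloroethyl chlorosulfate (ClS(=O)(=O)OCC(Cl)(Cl)Cl), Et3N and DMAP in THF (0 °C to rt) would give the aryl 2,2,2-trichloroethyl sulfate diester F6. Trifluoroacetic acid in CH2Cl2 at 0 °C would cleave the silylethyl carbamate to the N4-unprotected trichloroethyl sulfate F7. Zn dust and HCO2NH4 in MeOH at rt would then remove the trichloroethyl group by reductive β-elimination. The fallback comes back to the route at 16.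

Further compounds
F1 | step 8 | 2,5-dioxopyrrolidin-1-yl (E)-3-(4-boronophenyl)prop-2-enoate | O=C(/C=C/c1ccc(cc1)B(O)O)ON1C(=O)CCC1=O
F2 | step 8 | N1-[(E)-4-boronocinnamoyl]-N8-[(E)-4-allyloxy-3-hydroxycinnamoyl]spermidine | OB(O)c1ccc(cc1)/C=C/C(=O)NCCCNCCCCNC(=O)/C=C/c1ccc(OCC=C)c(O)c1
F3 | step 8 | N1-[(E)-4-boronocinnamoyl]-N8-[(E)-4-allyloxy-3-hydroxycinnamoyl]-N4-[2-(trimethylsilyl)ethoxycarbonyl]spermidine | OB(O)c1ccc(cc1)/C=C/C(=O)NCCCN(C(=O)OCC[Si](C)(C)C)CCCCNC(=O)/C=C/c1ccc(OCC=C)c(O)c1
F4 | step 7 | (E)-N-[4-(hexahydropyrimidin-1-yl)butyl]-3-[3-hydroxy-4-(prop-2-en-1-yloxy)phenyl]prop-2-enamide | O=C(/C=C/c1ccc(OCC=C)c(O)c1)NCCCCN1CCCNC1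
F5 | step 7 | (E)-N-[4-[3-[(E)-3-(4-iodophenyl)prop-2-enoyl]hexahydropyrimidin-1-yl]butyl]-3-[3-hydroxy-4-(prop-2-en-1-yloxy)phenyl]prop-2-enamide | O=C(/C=C/c1ccc(OCC=C)c(O)c1)NCCCCN1CCCN(C1)C(=O)/C=C/c1ccc(I)cc1
F6 | step 11 | N4-Teoc macrocycle ring A C4 (2,2,2-trichloroethyl) sulfate diester | O=C1/C=C/c2ccc(OS(=O)(=O)OCC(Cl)(Cl)Cl)c(c2)Oc2ccc(cc2)/C=C/C(=O)NCCCN(C(=O)OCC[Si](C)(C)C)CCCCN1
F7 | step 11 | N4–H macrocycle ring A C4 (2,2,2-trichloroethyl) sulfate diester | O=C1/C=C/c2ccc(OS(=O)(=O)OCC(Cl)(Cl)Cl)c(c2)Oc2ccc(cc2)/C=C/C(=O)NCCCNCCCCN1
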